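**Strategy.** Everything rests on cutting the hexasubstituted benzene ring of the isochromanone (C4a, C5, C6, C7, C8, C8a) at C4a–C5 and C8–C8a. That ring bears 1,3-related oxygens on C6 and C8, a methyl on C5, the C1 carboxyl on C8a and the C4 chain on C4a. This is the imprint of a β-keto-ester bis(silyloxy)diene on an alkynoate. One thermal [4+2] cycloaddition with loss of methanol should therefore give resorcylate 24 with all six positions settled. The dienophile 17 is a benzyl hex-2-ynoate that already holds the C4 stereocentre, a triethylsilyl-masked C3 carbinol and the benzyl-protected right-hand benzoate. C3 oxidation and neutral hydrogenolysis then close the lactol.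

Key step: step 12

Remarks on the chemistry
- Numbering: the isochromanone numbering of the target is used for all intermediates (C1 lactone carbonyl, O2, C3 lactol carbon, C4 methine, C4a to C8a arene). The target is (3R,4S).
- Assumption: C3 is a lactol centre that equilibrates through keto acid 28. The (3R) epimer has the anomeric OH axial and anti to the pseudo-axial C4 methyl, with the acyloxymethyl group equatorial, and is taken to be the thermodynamic one.
- Design: the C3 carbinol is later oxidised, so its configuration is irrelevant and both C3 epimers converge. C3 carries a triethylsilyl rather than a bulkier silyl ether. It must later leave quickly under buffered fluoride, beside an ester that could capture the free alcohol as a lactone.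

Step 1
Reactants: 1 4,5-dimethylresorcinol
Product: 3 2,4-dihydroxy-5,6-dimethylbenzaldehyde, via aryl iminium chloride 2 (not isolated)
Conditions: POCl3 (1.2 equiv), DMF, MeCN, 0 °C to rt; then H2O, 50 °C
Reagents that add atoms: N,N-dimethylformamide CN(C)C=O; water O
Why: Vilsmeier–Haack formylation attacks the ring carbon that is ortho to one hydroxyl and para to the other rather than the carbon squeezed between both hydroxyls, and hydrolysis of iminium salt 2 releases the aldehyde.

Step 2
Reactants: 3 2,4-dihydroxy-5,6-dimethylbenzaldehyde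
Product: 4 2,4-bis(benzyloxy)-5,6-dimethylbenzaldehyde
Conditions: BnBr (2.5 equiv), K2CO3, DMF, 60 °C
Reagents that add atoms: benzyl bromide BrCc1ccccc1
Why: Double Williamson etherification, warmed so that the hydrogen-bonded ortho phenol also reacts, installs ethers that fall in the final hydrogenolysis.

Step 3
Reactants: 4 2,4-bis(benzyloxy)-5,6-dimethylbenzaldehyde
Product: 5 2,4-bis(benzyloxy)-5,6-dimethylbenzoic acid
Conditions: NaClO2, NaH2PO4, 2-methylbut-2-ene, t-BuOH/THF/H2O, rt
Reagents that add atoms: sodium chlorite [Na+].[O-]Cl=O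
Why: Pinnick oxidation converts hindered electron-rich benzaldehydes into acids, and the alkene scavenger intercepts hypochlorous acid before it can chlorinate the one free ring position.

Step 4
Reactants: 5 2,4-bis(benzyloxy)-5,6-dimethylbenzoic acid; 6 allyl bromide
Product: 7 allyl 2,4-bis(benzyloxy)-5,6-dimethylbenzoate
Conditions: K2CO3, DMF, rt
Reagents that add atoms: none
Why: O-alkylation of the carboxylate (SN2 on allyl bromide) avoids attack at the di-ortho-substituted carbonyl group, which is the dependable way to esterify such hindered acids.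

Step 5
Reactants: 7 allyl 2,4-bis(benzyloxy)-5,6-dimethylbenzoate
Product: 9 2-oxoethyl 2,4-bis(benzyloxy)-5,6-dimethylbenzoate, via vicinal diol 8 (not isolated)
Conditions: OsO4 (2 mol %), NaIO4 (4 equiv), 2,6-lutidine, dioxane/H2O 3:1, rt
Reagents that add atoms: osmium tetroxide O=[Os](=O)(=O)=O; sodium periodate [Na+].[O-]I(=O)(=O)=O
Why: Lemieux–Johnson cleavage (catalytic dihydroxylation to 8, then periodate scission) touches only the terminal alkene, whereas ozone could also attack the dialkoxyarene, and lutidine suppresses over-oxidation.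

Step 6
Reactants: 10 (R)-but-3-yn-2-ol
Product: 11 (R)-but-3-yn-2-yl methanesulfonate
Conditions: MsCl, Et3N, CH2Cl2, −78 to 0 °C
Reagents that add atoms: methanesulfonyl chloride CS(=O)(=O)Cl
Why: Sulfonylation at oxygen leaves the C–O bond and hence the (R) configuration untouched.

Step 7
Reactants: 11 (R)-but-3-yn-2-yl methanesulfonate; 9 2-oxoethyl 2,4-bis(benzyloxy)-5,6-dimethylbenzoate
Product: 13 (2S,3S)-2-hydroxy-3-methylpent-4-yn-1-yl 2,4-bis(benzyloxy)-5,6-dimethylbenzoate, via (P)-allenylzinc mesylate 12 (not isolated)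
Conditions: Pd(OAc)2 (5 mol %), PPh3 (5 mol %), Et2Zn (3 equiv), THF, −78 to −20 °C; aq NH4Cl
Reagents that add atoms: none
Why: In this Marshall–Tamaru propargylation Pd(0) displaces the mesylate anti (SN2′), transmetalation gives allenylzinc 12, and its cyclic SE2′ addition forms the new C–C bond on the face opposite the departed mesylate, so (R)-11 gives (S)-C4 by chirality transfer while the chair-like transition state favours the anti (3S) carbinol, whose configuration is erased later.

Step 8
Reactants: 13 (2S,3S)-2-hydroxy-3-methylpent-4-yn-1-yl 2,4-bis(benzyloxy)-5,6-dimethylbenzoate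
Product: 14 (2S,3S)-3-methyl-2-(triethylsilyloxy)pent-4-yn-1-yl 2,4-bis(benzyloxy)-5,6-dimethylbenzoate
Conditions: TESCl, imidazole, CH2Cl2, 0 °C to rt
Reagents that add atoms: chlorotriethylsilane CC[Si](Cl)(CC)CC
Why: Routine silylation under weakly basic conditions gives the hindered aroyl group no opportunity for a 1,2-shift and installs a group that survives base and heat yet is cleaved far more readily than a bulkier silyl ether.

Step 9
Reactants: 14 (2S,3S)-3-methyl-2-(triethylsilyloxy)pent-4-yn-1-yl 2,4-bis(benzyloxy)-5,6-dimethylbenzoate; 15 benzyl chloroformate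
Product: 17 benzyl (4S,5S)-6-{[2,4-bis(benzyloxy)-5,6-dimethylbenzoyl]oxy}-4-methyl-5-(triethylsilyloxy)hex-2-ynoate, via alkynylmagnesium bromide 16 (not isolated)
Conditions: EtMgBr (1.05 equiv), THF, 0 °C to rt; then added to 15 (2 equiv), THF, −40 to 0 °C
Reagents that add atoms: none
Why: Metalation of a terminal alkyne by a Grignard reagent and acylation with a chloroformate is classical alkynoate synthesis, the di-ortho-substituted benzoate resists addition and its ortho methyl is not deprotonated by this base, and inverse addition into excess 15 keeps the product away from basic acetylide so that C4 is not scrambled through the allenoate.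

Step 10
Reactants: 18 methyl 3-oxopentanoate
Product: 19 methyl 3-(trimethylsilyloxy)pent-2-enoate
Conditions: TMSCl, Et3N, hexane, rt
Reagents that add atoms: chlorotrimethylsilane C[Si](C)(C)Cl
Why: O-silylation of the enolised β-keto ester gives the conjugated silyl enol ether, whose double-bond geometry is irrelevant because that bond becomes the central single bond of the diene.

Step 11
Reactants: 19 methyl 3-(trimethylsilyloxy)pent-2-enoate
Product: 21 (1Z,3Z)-1-methoxy-1,3-bis(trimethylsilyloxy)penta-1,3-diene, via lithium dienolate 20 (not isolated)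
Conditions: LDA (commercial solution, 1.1 equiv), THF, −78 °C; TMSCl, −78 °C to rt; distillation
Reagents that add atoms: chlorotrimethylsilane C[Si](C)(C)Cl
Why: Kinetic γ-deprotonation gives extended enolate 20, which is silylated on the ester oxygen to the ketene silyl acetal, and the methyl group should settle trans to the diene chain (3Z), the geometry that can reach the s-cis conformer.

Step 12
Reactants: 17 benzyl (4S,5S)-6-{[2,4-bis(benzyloxy)-5,6-dimethylbenzoyl]oxy}-4-methyl-5-(triethylsilyloxy)hex-2-ynoate; 21 (1Z,3Z)-1-methoxy-1,3-bis(trimethylsilyloxy)penta-1,3-diene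
Product: 24 benzyl 6-[(2S,3S)-4-{[2,4-bis(benzyloxy)-5,6-dimethylbenzoyl]oxy}-3-(triethylsilyloxy)butan-2-yl]-2,4-dihydroxy-5-methylbenzoate, via cyclohexa-1,4-diene cycloadduct 22 (not isolated), via bis(trimethylsilyl) aryl ether 23 (not isolated)
Conditions: 21 (4 equiv, distilled amine-free), neat, sealed silylated glass tube, argon, 125 °C; then THF/10% aq citric acid, rt
Reagents that add atoms: none
Why: A thermal, concerted but asynchronous normal-electron-demand Diels–Alder reaction joins the nucleophilic methyl-bearing terminus of 21 to the β-carbon of ynoate 17 (C5–C4a) and the ketene-acetal carbon to the α-carbon (C8–C8a), so the six-membered carbocycle closes in one intermolecular [4+2] event to give 22. Adduct 22 carries a mixed methyl silyl ketal at C8 and a hydrogen at C5, so 1,4-loss of methanol gives arene 23, whose two aryl trimethylsilyl ethers are cleaved by aqueous citric acid while the secondary triethylsilyl ether stays. The closest known chemistry is the cycloaddition–aromatisation of 1-alkoxy-1,3-bis(silyloxy)dienes with alkynoates to resorcylates, here in a hindered case that calls for excess diene, high concentration and heat. Only regioselectivity is needed, and it follows from matched polarisation (largest HOMO coefficient at the remote diene terminus, largest LUMO coefficient at the ynoate β-carbon), which puts O8 beside the ester and the C5 methyl beside the side chain, while the ynoate is the only dienophile in 17. No lasting stereocentre is made, because the sp3 centres at C5 and C8 of 22 vanish on aromatisation and C4 is a spectator. The C4 hydrogen is vinylogously acidified by the ynoate, so amine-free diene and silylated glass are used to shut off base-mediated alkyne–allene isomerisation.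

Step 13
Reactants: 24 benzyl 6-[(2S,3S)-4-{[2,4-bis(benzyloxy)-5,6-dimethylbenzoyl]oxy}-3-(triethylsilyloxy)butan-2-yl]-2,4-dihydroxy-5-methylbenzoate
Product: 25 benzyl 6-[(2S,3S)-4-{[2,4-bis(benzyloxy)-5,6-dimethylbenzoyl]oxy}-3-(triethylsilyloxy)butan-2-yl]-2-hydroxy-4-methoxy-5-methylbenzoate
Conditions: MeI (1.1 equiv), K2CO3 (1.2 equiv), acetone, rt
Reagents that add atoms: iodomethane CI
Why: Williamson methylation selects the C6 phenol because the C8 phenol is locked in a hydrogen bond to the ester carbonyl and is less acidic and less nucleophilic, a standard distinction in resorcylates.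

Step 14
Reactants: 25 benzyl 6-[(2S,3S)-4-{[2,4-bis(benzyloxy)-5,6-dimethylbenzoyl]oxy}-3-(triethylsilyloxy)butan-2-yl]-2-hydroxy-4-methoxy-5-methylbenzoate
Product: 26 benzyl 6-[(2S,3S)-4-{[2,4-bis(benzyloxy)-5,6-dimethylbenzoyl]oxy}-3-hydroxybutan-2-yl]-2-hydroxy-4-methoxy-5-methylbenzoate
Conditions: HF·pyridine, pyridine, THF, 0 °C; crude product used at once
Reagents that add atoms: none
Why: Buffered fluoride desilylation cleaves the secondary triethylsilyl ether without ever forming an alkoxide, so neither closure onto the deactivated, hydrogen-bonded benzyl ester nor a 1,2-shift of the hindered aroyl group should compete.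

Step 15
Reactants: 26 benzyl 6-[(2S,3S)-4-{[2,4-bis(benzyloxy)-5,6-dimethylbenzoyl]oxy}-3-hydroxybutan-2-yl]-2-hydroxy-4-methoxy-5-methylbenzoate
Product: 27 benzyl 6-[(2S)-4-{[2,4-bis(benzyloxy)-5,6-dimethylbenzoyl]oxy}-3-oxobutan-2-yl]-2-hydroxy-4-methoxy-5-methylbenzoate
Conditions: Dess–Martin periodinane (1.5 equiv), pyridine (5 equiv), CH2Cl2, 0 °C
Reagents that add atoms: none
Why: Dess–Martin oxidation runs under buffered, non-enolising conditions and tolerates the chelated phenol, and the C4 hydrogen of the new ketone is slow to enolise because the di-ortho-substituted arene cannot become coplanar with an enol.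

Step 16
Reactants: 27 benzyl 6-[(2S)-4-{[2,4-bis(benzyloxy)-5,6-dimethylbenzoyl]oxy}-3-oxobutan-2-yl]-2-hydroxy-4-methoxy-5-methylbenzoate
Product: 29 [(3R,4S)-3,8-dihydroxy-6-methoxy-4,5-dimethyl-1-oxo-3,4-dihydro-1H-isochromen-3-yl]methyl 2,4-dihydroxy-5,6-dimethylbenzoate, via open keto acid 28 (not isolated)
Conditions: H2 (1 atm), 10% Pd/C, EtOAc, rt
Reagents that add atoms: none
Why: Neutral hydrogenolysis removes the benzyl ester and both benzyl ethers without touching the non-benzylic ketone, keto acid 28 closes by 6-exo-trig addition of the carboxyl group to the activated α-acyloxy ketone, and ring–chain equilibration under control of C4 should settle C3 as the (R) lactol with the anomeric hydroxyl axial and anti to the pseudo-axial C4 methyl.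

**Compound list**

1 | 4,5-dimethylresorcinol | Cc1cc(O)cc(O)c1C | starting material
2 | N-[(2,4-dihydroxy-5,6-dimethylphenyl)methylidene]-N-methylmethanaminium chloride (formed in situ) | C[N+](C)=Cc1c(O)cc(O)c(C)c1C.[Cl-] | intermediate
3 | 2,4-dihydroxy-5,6-dimethylbenzaldehyde | O=Cc1c(O)cc(O)c(C)c1C | intermediate
4 | 2,4-bis(benzyloxy)-5,6-dimethylbenzaldehyde | O=Cc1c(OCc2ccccc2)cc(OCc2ccccc2)c(C)c1C | intermediate
5 | 2,4-bis(benzyloxy)-5,6-dimethylbenzoic acid | OC(=O)c1c(OCc2ccccc2)cc(OCc2ccccc2)c(C)c1C | intermediate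
6 | allyl bromide | C=CCBr | starting material
7 | allyl 2,4-bis(benzyloxy)-5,6-dimethylbenzoate | C=CCOC(=O)c1c(OCc2ccccc2)cc(OCc2ccccc2)c(C)c1C | intermediate
8 | 2,3-dihydroxypropyl 2,4-bis(benzyloxy)-5,6-dimethylbenzoate (racemic, formed in situ) | OCC(O)COC(=O)c1c(OCc2ccccc2)cc(OCc2ccccc2)c(C)c1C | intermediate
9 | 2-oxoethyl 2,4-bis(benzyloxy)-5,6-dimethylbenzoate | O=CCOC(=O)c1c(OCc2ccccc2)cc(OCc2ccccc2)c(C)c1C | intermediate
10 | (R)-but-3-yn-2-ol | C[C@@H](O)C#C | starting material
11 | (R)-but-3-yn-2-yl methanesulfonate | C[C@@H](OS(C)(=O)=O)C#C | intermediate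
12 | (P)-buta-1,2-dien-1-ylzinc methanesulfonate (formed in situ; the axial chirality is given in the name only) | CC=C=C[Zn]OS(C)(=O)=O | intermediate
13 | (2S,3S)-2-hydroxy-3-methylpent-4-yn-1-yl 2,4-bis(benzyloxy)-5,6-dimethylbenzoate | C#C[C@H](C)[C@H](O)COC(=O)c1c(OCc2ccccc2)cc(OCc2ccccc2)c(C)c1C | intermediate
14 | (2S,3S)-3-methyl-2-(triethylsilyloxy)pent-4-yn-1-yl 2,4-bis(benzyloxy)-5,6-dimethylbenzoate | C#C[C@H](C)[C@H](O[Si](CC)(CC)CC)COC(=O)c1c(OCc2ccccc2)cc(OCc2ccccc2)c(C)c1C | intermediate
15 | benzyl chloroformate | O=C(Cl)OCc1ccccc1 | starting material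
16 | alkynylmagnesium bromide of 14 (formed in situ) | Br[Mg]C#C[C@H](C)[C@H](O[Si](CC)(CC)CC)COC(=O)c1c(OCc2ccccc2)cc(OCc2ccccc2)c(C)c1C | intermediate
17 | benzyl (4S,5S)-6-{[2,4-bis(benzyloxy)-5,6-dimethylbenzoyl]oxy}-4-methyl-5-(triethylsilyloxy)hex-2-ynoate | O=C(OCc1ccccc1)C#C[C@H](C)[C@H](O[Si](CC)(CC)CC)COC(=O)c1c(OCc2ccccc2)cc(OCc2ccccc2)c(C)c1C | intermediate
18 | methyl 3-oxopentanoate | CCC(=O)CC(=O)OC | starting material
19 | methyl 3-(trimethylsilyloxy)pent-2-enoate (E/Z not relevant) | CCC(O[Si](C)(C)C)=CC(=O)OC | intermediate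
20 | lithium 1-methoxy-3-(trimethylsilyloxy)penta-1,3-dien-1-olate (formed in situ) | C/C=C(O[Si](C)(C)C)/C=C(/OC)[O-].[Li+] | intermediate
21 | (1Z,3Z)-1-methoxy-1,3-bis(trimethylsilyloxy)penta-1,3-diene | C/C=C(O[Si](C)(C)C)/C=C(/OC)O[Si](C)(C)C | intermediate
22 | cyclohexa-1,4-diene cycloadduct with OMe and OTMS on C8, OTMS on C6, H and CH3 on C5 (C5 and C8 unassigned, formed in situ) | COC1(O[Si](C)(C)C)C=C(O[Si](C)(C)C)C(C)C([C@H](C)[C@H](O[Si](CC)(CC)CC)COC(=O)c2c(OCc3ccccc3)cc(OCc3ccccc3)c(C)c2C)=C1C(=O)OCc1ccccc1 | intermediate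
23 | 6,8-bis(trimethylsilyl) ether of 24 (formed in situ) | C[Si](C)(C)Oc1cc(O[Si](C)(C)C)c(C(=O)OCc2ccccc2)c(c1C)[C@H](C)[C@H](O[Si](CC)(CC)CC)COC(=O)c1c(OCc2ccccc2)cc(OCc2ccccc2)c(C)c1C | intermediate
24 | benzyl 6-[(2S,3S)-4-{[2,4-bis(benzyloxy)-5,6-dimethylbenzoyl]oxy}-3-(triethylsilyloxy)butan-2-yl]-2,4-dihydroxy-5-methylbenzoate | Oc1cc(O)c(C(=O)OCc2ccccc2)c(c1C)[C@H](C)[C@H](O[Si](CC)(CC)CC)COC(=O)c1c(OCc2ccccc2)cc(OCc2ccccc2)c(C)c1C | intermediate
25 | benzyl 6-[(2S,3S)-4-{[2,4-bis(benzyloxy)-5,6-dimethylbenzoyl]oxy}-3-(triethylsilyloxy)butan-2-yl]-2-hydroxy-4-methoxy-5-methylbenzoate | COc1cc(O)c(C(=O)OCc2ccccc2)c(c1C)[C@H](C)[C@H](O[Si](CC)(CC)CC)COC(=O)c1c(OCc2ccccc2)cc(OCc2ccccc2)c(C)c1C | intermediate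
26 | benzyl 6-[(2S,3S)-4-{[2,4-bis(benzyloxy)-5,6-dimethylbenzoyl]oxy}-3-hydroxybutan-2-yl]-2-hydroxy-4-methoxy-5-methylbenzoate | COc1cc(O)c(C(=O)OCc2ccccc2)c(c1C)[C@H](C)[C@H](O)COC(=O)c1c(OCc2ccccc2)cc(OCc2ccccc2)c(C)c1C | intermediate
27 | benzyl 6-[(2S)-4-{[2,4-bis(benzyloxy)-5,6-dimethylbenzoyl]oxy}-3-oxobutan-2-yl]-2-hydroxy-4-methoxy-5-methylbenzoate | COc1cc(O)c(C(=O)OCc2ccccc2)c(c1C)[C@H](C)C(=O)COC(=O)c1c(OCc2ccccc2)cc(OCc2ccccc2)c(C)c1C | intermediate
28 | 6-{(2S)-4-[(2,4-dihydroxy-5,6-dimethylbenzoyl)oxy]-3-oxobutan-2-yl}-2-hydroxy-4-methoxy-5-methylbenzoic acid (formed in situ) | COc1cc(O)c(C(O)=O)c(c1C)[C@H](C)C(=O)COC(=O)c1c(O)cc(O)c(C)c1C | intermediate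
29 | [(3R,4S)-3,8-dihydroxy-6-methoxy-4,5-dimethyl-1-oxo-3,4-dihydro-1H-isochromen-3-yl]methyl 2,4-dihydroxy-5,6-dimethylbenzoate (CNP0072952.2) | COc1cc(O)c2c(c1C)[C@H](C)[C@](O)(COC(=O)c1c(O)cc(O)c(C)c1C)OC2=O | target

**Step count.** Total: 16 steps. Longest linear sequence: 13 steps (steps 1–5, 7–9, 12–16).

**Steps most likely to fail**

1. **Step 12.**
   - What may go wrong: bond formation between two substituted termini may be sluggish. The diene may decay thermally before it is consumed. Base-triggered alkyne-to-allene isomerisation would erode C4.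
   - Fallback, from 17 back to 24: the steric load is taken out of the cycloaddition and the C5 methyl is added afterwards. Compound 17 is heated with commercial 1-methoxy-1,3-bis(trimethylsilyloxy)buta-1,3-diene, whose reacting terminus is an unsubstituted CH2. The same citric acid work-up should give the C5-unsubstituted resorcylate F1. Bromination with NBS (1 equiv, CH2Cl2, −20 °C) is aimed at C5, the position para to the chelated C8 hydroxyl that halogenation of 6-alkylresorcylates favours. It should give the 5-bromoresorcylate F2. Suzuki–Miyaura methylation (trimethylboroxine, Pd(OAc)2/SPhos, K3PO4, dioxane, 90 °C) then leads to 24.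

2. **Step 14.**
   - What may go wrong: the freed C3 hydroxyl may close onto the neighbouring benzyl ester, or the aroyl group may migrate 1,2, before the oxidation can take place.
   - Fallback, from 25 back to 27: the silyl ether is converted directly into the ketone with IBX in DMSO at rt, a known oxidative cleavage of triethylsilyl ethers. The alcohol is consumed as it forms and is never handled, so steps 14 and 15 merge. This path makes no new compound (F0).

3. **Step 7.**
   - What may go wrong: chirality transfer may be incomplete through racemisation of the allenylmetal. The α-acyloxy aldehyde may be lost through hydration, enolisation or acyl transfer within the zinc alkoxide.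
   - Fallback, from 11 and 5 back to 13: the C3–C4 bond is made on a simple, robust aldehyde and the hindered ester is installed afterwards by carboxylate alkylation. The same Pd/Et2Zn conditions applied to 11 and commercial (tert-butyldimethylsilyloxy)acetaldehyde should give the silyl-protected homopropargylic alcohol F3. TBAF in THF gives the alkynyl 1,2-diol F4. Tin-catalysed selective sulfonylation (TsCl, Et3N, Bu2SnO 2 mol %, CH2Cl2) gives the primary tosylate F5. The caesium salt of 5 (Cs2CO3, DMF, 50 °C) displaces the tosylate, directly or through the terminal epoxide, without touching the C2–O bond, and this gives 13.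

Further compounds
F1 | step 12 | benzyl 2-[(2S,3S)-4-{[2,4-bis(benzyloxy)-5,6-dimethylbenzoyl]oxy}-3-(triethylsilyloxy)butan-2-yl]-4,6-dihydroxybenzoate | Oc1cc(O)c(C(=O)OCc2ccccc2)c(c1)[C@H](C)[C@H](O[Si](CC)(CC)CC)COC(=O)c1c(OCc2ccccc2)cc(OCc2ccccc2)c(C)c1C
F2 | step 12 | benzyl 6-[(2S,3S)-4-{[2,4-bis(benzyloxy)-5,6-dimethylbenzoyl]oxy}-3-(triethylsilyloxy)butan-2-yl]-5-bromo-2,4-dihydroxybenzoate | Oc1cc(O)c(C(=O)OCc2ccccc2)c(c1Br)[C@H](C)[C@H](O[Si](CC)(CC)CC)COC(=O)c1c(OCc2ccccc2)cc(OCc2ccccc2)c(C)c1C
F0 | step 14 | none | none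
F3 | step 7 | (2S,3S)-1-(tert-butyldimethylsilyloxy)-3-methylpent-4-yn-2-ol | C#C[C@H](C)[C@H](O)CO[Si](C)(C)C(C)(C)C
F4 | step 7 | (2S,3S)-3-methylpent-4-yne-1,2-diol | C#C[C@H](C)[C@H](O)CO
F5 | step 7 | (2S,3S)-2-hydroxy-3-methylpent-4-yn-1-yl 4-methylbenzenesulfonate | C#C[C@H](C)[C@H](O)COS(=O)(=O)c1ccc(C)cc1
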